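**Plan (labdane numbering)**

1. Retrosynthesis cuts, in this order: C12–C13 (B-alkyl Suzuki–Miyaura coupling that brings in the finished ester); C11–C12 and C9–H (methylenation and hydroboration of a C9 exocyclic methylene); C1–C2 (aldol condensation, ring A); and last C5–C6 together with C9–C10 (Diels–Alder reaction, ring B).
2. Enabling feature: ring B is a cyclohexene whose C7=C8 bond lies opposite the C5–C10 fusion bond, so C6=C7–C8=C9 is a diene and C5=C10 an (E)-dienophile. With C9 as the central sp carbon of a vinylallene, the quaternary C10 forms at an unhindered carbon and C9 is not a stereocentre in the cycloaddition.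
3. Forward: ring B first (3-methylpenta-1,2,4-triene plus an (E)-keto enal that already holds quaternary C4 and the C3 carbonyl), ring A second (aldol condensation), then C3–OH, C9–H and the side chain.
4. Stereochemistry: C5/C10 relative configuration from the E-enal (suprafacial addition), absolute from a chiral oxazaborolidinium Lewis acid; C3 from equatorial hydride delivery by LiBH(s-Bu)3; C9 from hydroboration anti to the angular methyl; C13=C14 (E) from syn-hydrozirconation and stereoretentive coupling; the acid stereocentre is purchased.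

Key step: step 6

Assumption: the (R)-configured oxazaborolidine–AlBr3 catalyst is taken to leave the C2-Si face of the keto enal open, as in the accepted model for 2-substituted enals; if the sense proves opposite, the (S)-catalyst is used with no other change.

**Route**

Step 1
Reactants: 1 prop-2-yn-1-ol; 2 bromoethene
Product: 3 pent-4-en-2-yn-1-ol
Conditions: Pd(PPh3)2Cl2 (2 mol %), CuI (4 mol %), Et2NH, THF, 0 °C → rt
Reagents that add atoms: none
Why: Sonogashira coupling of a terminal alkyne with a vinyl bromide is reliable and leaves the primary alcohol untouched.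

Step 2
Reactants: 3 pent-4-en-2-yn-1-ol
Product: 4 pent-4-en-2-yn-1-yl methanesulfonate
Conditions: MsCl, Et3N, CH2Cl2, −30 °C
Reagents that add atoms: methanesulfonyl chloride CS(=O)(=O)Cl
Why: Sulfonylation of the primary propargylic alcohol installs the leaving group needed for SN2′ substitution.

Step 3
Reactants: 4 pent-4-en-2-yn-1-yl methanesulfonate
Product: 5 3-methylpenta-1,2,4-triene
Conditions: MeMgBr, CuBr·SMe2 (10 mol %), LiBr, Bu2O, −60 → 0 °C; volatile product distilled off
Reagents that add atoms: methylmagnesium bromide C[Mg]Br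
Why: Copper-catalysed anti-SN2′ substitution of a propargylic sulfonate by a Grignard reagent is the standard allene synthesis and places the methyl group on the alkyne carbon that carries the vinyl group.

Step 4
Reactants: 6 4-(2-methylprop-1-en-1-yl)morpholine
Product: 8 2,2-dimethyl-3-oxobutanal, via acyliminium chloride 7 (not isolated)
Conditions: AcCl, Et2O, 0 °C → rt; then 1 M aq HCl, rt
Reagents that add atoms: acetyl chloride CC(=O)Cl; water O
Why: Stork enamine C-acylation of an aldehyde enamine followed by hydrolysis should give the 2,2-disubstituted 3-oxo aldehyde, which cannot enolise at the quaternary carbon.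

Step 5
Reactants: 8 2,2-dimethyl-3-oxobutanal; 9 2-(triphenylphosphoranylidene)propanal
Product: 10 (2E)-2,4,4-trimethyl-5-oxohex-2-enal
Conditions: toluene, 100 °C
Reagents that add atoms: none
Why: Wittig olefination with a formyl-stabilised ylide attacks only the aldehyde (not the ketone) and should give the E-trisubstituted enal.

Step 6
Reactants: 5 3-methylpenta-1,2,4-triene; 10 (2E)-2,4,4-trimethyl-5-oxohex-2-enal
Product: 11 (1R,6S)-1,3-dimethyl-2-methylidene-6-(2-methyl-3-oxobutan-2-yl)cyclohex-3-ene-1-carbaldehyde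
Conditions: 5 (3 equiv), (R)-B-(o-tolyl) diphenylprolinol oxazaborolidine (20 mol %), AlBr3 (16 mol %), CH2Cl2, −78 → −40 °C
Reagents that add atoms: none
Why: Normal-demand Diels–Alder reaction in which the s-cis diene unit of 5 (vinyl group plus the adjacent allene double bond) adds suprafacially to the C2=C3 bond of the Lewis-acid-bound enal 10, concerted but asynchronous, the C5–C6 bond (enal C3 to the vinyl CH2) running ahead of the C9–C10 bond (enal C2 to the central allene carbon). The closest known reaction types are the oxazaborolidinium-catalysed enantioselective Diels–Alder reactions of 2-methyl-substituted enals and the cycloadditions of vinylallenes that give 2-methylidenecyclohex-3-enes. Ring B is closed by [4+2] cycloaddition, both ring bonds being made in the one step. The new stereocentres are C10 and C5: their relative configuration (methyl cis to the tert-alkyl group, hence the later trans ring fusion) follows stereospecifically from the E geometry of 10, and their absolute configuration from the catalyst, which should admit the diene only to the C2-Si face of the bound s-trans enal. The step needs regioselectivity (formyl-bearing carbon to the sp carbon), which should be secured by the larger HOMO coefficient at the vinyl terminus of a vinylallene and by sterics, since the neopentyl-type β-carbon meets the unsubstituted CH2 and the quaternary centre forms at the unhindered sp carbon. Endo/exo selectivity is of no consequence because the allene carbon becomes an exocyclic alkene, so that C9 is left to step 10.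

Step 7
Reactants: 11 (1R,6S)-1,3-dimethyl-2-methylidene-6-(2-methyl-3-oxobutan-2-yl)cyclohex-3-ene-1-carbaldehyde
Product: 13 (4aR,8aS)-1,1,4a,6-tetramethyl-5-methylidene-4a,5,8,8a-tetrahydronaphthalen-2(1H)-one, via aldol adduct 12 (not isolated)
Conditions: KOH (0.3 equiv), MeOH, rt → 50 °C
Reagents that add atoms: none
Why: Intramolecular aldol condensation in which the methyl ketone is the only enolisable position and the neopentyl aldehyde the only electrophile should close ring A as the 1-en-3-one, with the trans ring fusion already fixed in step 6.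

Step 8
Reactants: 13 (4aR,8aS)-1,1,4a,6-tetramethyl-5-methylidene-4a,5,8,8a-tetrahydronaphthalen-2(1H)-one
Product: 14 (4aR,8aS)-1,1,4a,6-tetramethyl-5-methylidene-3,4,4a,5,8,8a-hexahydronaphthalen-2(1H)-one
Conditions: [(Ph3P)CuH]6 (0.25 equiv), H2O (3 equiv), toluene, rt
Reagents that add atoms: none
Why: Conjugate reduction with the phosphine-stabilised copper hydride (Stryker reagent) should reduce only the enone C=C and leave the unactivated semicyclic diene alone.

Step 9
Reactants: 14 (4aR,8aS)-1,1,4a,6-tetramethyl-5-methylidene-3,4,4a,5,8,8a-hexahydronaphthalen-2(1H)-one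
Product: 15 (2S,4aR,8aS)-1,1,4a,6-tetramethyl-5-methylidene-1,2,3,4,4a,5,8,8a-octahydronaphthalen-2-ol
Conditions: LiBH(s-Bu)3 (1.5 equiv), THF, −78 °C; then H2O
Reagents that add atoms: none
Why: Bulky trialkylborohydride reduction delivers hydride along the equatorial trajectory of the 4,4-dimethyl-3-ketone and should therefore give the axial (3S) alcohol, anti to the C10 methyl.

Step 10
Reactants: 15 (2S,4aR,8aS)-1,1,4a,6-tetramethyl-5-methylidene-1,2,3,4,4a,5,8,8a-octahydronaphthalen-2-ol
Product: 17 (2S,4aR,5R,8aS)-5-(hydroxymethyl)-1,1,4a,6-tetramethyl-1,2,3,4,4a,5,8,8a-octahydronaphthalen-2-ol, via bis-9-BBN adduct 16 (not isolated)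
Conditions: 9-BBN-H (2.3 equiv), THF, 0 °C → rt; then NaOH, H2O2, 0 °C
Reagents that add atoms: hydrogen peroxide OO
Why: Hydroboration–oxidation with 9-BBN should engage only the 1,1-disubstituted exocyclic alkene, boron going to the CH2 terminus and hydrogen to C9 from the face anti to the axial C10 methyl, which sets C9 with the new CH2OH group equatorial.

Step 11
Reactants: 17 (2S,4aR,5R,8aS)-5-(hydroxymethyl)-1,1,4a,6-tetramethyl-1,2,3,4,4a,5,8,8a-octahydronaphthalen-2-ol
Product: 18 (1R,4aS,6S,8aR)-6-hydroxy-2,5,5,8a-tetramethyl-1,4,4a,5,6,7,8,8a-octahydronaphthalene-1-carbaldehyde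
Conditions: TEMPO (10 mol %), PhI(OAc)2 (1.1 equiv), CH2Cl2, rt
Reagents that add atoms: none
Why: Oxoammonium (TEMPO) oxidation is selective for the primary alcohol over the hindered axial secondary one and is non-basic, so the β,γ-unsaturated aldehyde should not epimerise or conjugate.

Step 12
Reactants: 18 (1R,4aS,6S,8aR)-6-hydroxy-2,5,5,8a-tetramethyl-1,4,4a,5,6,7,8,8a-octahydronaphthalene-1-carbaldehyde
Product: 19 (2S,4aR,5R,8aS)-5-ethenyl-1,1,4a,6-tetramethyl-1,2,3,4,4a,5,8,8a-octahydronaphthalen-2-ol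
Conditions: Ph3PCH3Br (3 equiv), KOt-Bu (2.8 equiv), THF, 0 °C; then 18, −78 → 0 °C
Reagents that add atoms: methylidenetriphenylphosphorane C=P(c1ccccc1)(c1ccccc1)c1ccccc1
Why: Wittig methylenation with the non-stabilised ylide is fast at low temperature, which should outpace α-epimerisation, and turns the formyl group into the vinyl group needed for the final coupling.

Step 13
Reactants: 20 but-2-yn-1-ol; 21 (3S)-3-methylpentanoic acid
Product: 22 but-2-yn-1-yl (3S)-3-methylpentanoate
Conditions: DCC, DMAP (10 mol %), CH2Cl2, 0 °C → rt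
Reagents that add atoms: none
Why: Steglich esterification joins the purchased (S)-acid to the propargylic alcohol without touching the β-stereocentre.

Step 14
Reactants: 22 but-2-yn-1-yl (3S)-3-methylpentanoate
Product: 24 (2E)-3-iodobut-2-en-1-yl (3S)-3-methylpentanoate, via alkenylzirconocene chloride 23 (not isolated)
Conditions: Cp2Zr(H)Cl (1.3 equiv), THF, rt; then I2, 0 °C
Reagents that add atoms: iodine II
Why: Hydrozirconation is a syn addition that, after equilibration with a slight excess of reagent, should place zirconium on the methyl-bearing alkyne carbon, and iodinolysis with retention then gives the E-vinyl iodide.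

Step 15
Reactants: 19 (2S,4aR,5R,8aS)-5-ethenyl-1,1,4a,6-tetramethyl-1,2,3,4,4a,5,8,8a-octahydronaphthalen-2-ol; 24 (2E)-3-iodobut-2-en-1-yl (3S)-3-methylpentanoate
Product: 26 (2E)-5-[(1R,4aS,6S,8aS)-6-hydroxy-2,5,5,8a-tetramethyl-1,4,4a,5,6,7,8,8a-octahydronaphthalen-1-yl]-3-methylpent-2-en-1-yl (3S)-3-methylpentanoate, via B-alkyl-9-BBN adduct 25 (not isolated)
Conditions: 9-BBN-H (2.3 equiv), THF, rt; then 24, Pd(dppf)Cl2 (5 mol %), AsPh3 (5 mol %), Cs2CO3, DMF/H2O, rt
Reagents that add atoms: none
Why: B-alkyl Suzuki–Miyaura coupling, in which anti-Markovnikov hydroboration of the vinyl group (faster than that of the trisubstituted ring alkene) gives a primary alkylborane that should couple with the vinyl iodide with retention of the E geometry under conditions mild enough for the ester and the free alcohol.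

**Compound list**

1 | prop-2-yn-1-ol | C#CCO | starting material
2 | bromoethene | BrC=C | starting material
3 | pent-4-en-2-yn-1-ol | OCC#CC=C | intermediate
4 | pent-4-en-2-yn-1-yl methanesulfonate | CS(=O)(=O)OCC#CC=C | intermediate
5 | 3-methylpenta-1,2,4-triene | C=C=C(C)C=C | intermediate
6 | 4-(2-methylprop-1-en-1-yl)morpholine | CC(C)=CN1CCOCC1 | starting material
7 | 4-(2,2-dimethyl-3-oxobutylidene)morpholin-4-ium chloride | CC(=O)C(C)(C)C=[N+]1CCOCC1.[Cl-] | intermediate
8 | 2,2-dimethyl-3-oxobutanal | CC(=O)C(C)(C)C=O | intermediate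
9 | 2-(triphenylphosphoranylidene)propanal | CC(C=O)=P(c1ccccc1)(c1ccccc1)c1ccccc1 | starting material
10 | (2E)-2,4,4-trimethyl-5-oxohex-2-enal | CC(=O)C(C)(C)/C=C(\C)C=O | intermediate
11 | (1R,6S)-1,3-dimethyl-2-methylidene-6-(2-methyl-3-oxobutan-2-yl)cyclohex-3-ene-1-carbaldehyde | O=C[C@@]1(C)C(=C)C(C)=CC[C@@H]1C(C)(C)C(C)=O | intermediate
12 | (4aR,8aS)-4-hydroxy-1,1,4a,6-tetramethyl-5-methylidene-3,4,4a,5,8,8a-hexahydronaphthalen-2(1H)-one (both C-4 epimers) | O=C1CC(O)[C@@]2(C)C(=C)C(C)=CC[C@@H]2C1(C)C | intermediate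
13 | (4aR,8aS)-1,1,4a,6-tetramethyl-5-methylidene-4a,5,8,8a-tetrahydronaphthalen-2(1H)-one | O=C1C=C[C@@]2(C)C(=C)C(C)=CC[C@@H]2C1(C)C | intermediate
14 | (4aR,8aS)-1,1,4a,6-tetramethyl-5-methylidene-3,4,4a,5,8,8a-hexahydronaphthalen-2(1H)-one | O=C1CC[C@@]2(C)C(=C)C(C)=CC[C@@H]2C1(C)C | intermediate
15 | (2S,4aR,8aS)-1,1,4a,6-tetramethyl-5-methylidene-1,2,3,4,4a,5,8,8a-octahydronaphthalen-2-ol | O[C@H]1CC[C@@]2(C)C(=C)C(C)=CC[C@@H]2C1(C)C | intermediate
16 | 9-{[(1R,4aS,6S,8aS)-6-(9-borabicyclo[3.3.1]nonan-9-yloxy)-2,5,5,8a-tetramethyl-1,4,4a,5,6,7,8,8a-octahydronaphthalen-1-yl]methyl}-9-borabicyclo[3.3.1]nonane | C(B3C4CCCC3CCC4)[C@@H]1C(C)=CC[C@@H]2C(C)(C)[C@@H](OB3C4CCCC3CCC4)CC[C@@]12C | intermediate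
17 | (2S,4aR,5R,8aS)-5-(hydroxymethyl)-1,1,4a,6-tetramethyl-1,2,3,4,4a,5,8,8a-octahydronaphthalen-2-ol | OC[C@@H]1C(C)=CC[C@@H]2C(C)(C)[C@@H](O)CC[C@@]12C | intermediate
18 | (1R,4aS,6S,8aR)-6-hydroxy-2,5,5,8a-tetramethyl-1,4,4a,5,6,7,8,8a-octahydronaphthalene-1-carbaldehyde | O=C[C@@H]1C(C)=CC[C@@H]2C(C)(C)[C@@H](O)CC[C@@]12C | intermediate
19 | (2S,4aR,5R,8aS)-5-ethenyl-1,1,4a,6-tetramethyl-1,2,3,4,4a,5,8,8a-octahydronaphthalen-2-ol | C=C[C@@H]1C(C)=CC[C@@H]2C(C)(C)[C@@H](O)CC[C@@]12C | intermediate
20 | but-2-yn-1-ol | CC#CCO | starting material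
21 | (3S)-3-methylpentanoic acid | CC[C@H](C)CC(=O)O | starting material
22 | but-2-yn-1-yl (3S)-3-methylpentanoate | CC[C@H](C)CC(=O)OCC#CC | intermediate
23 | chlorido{(2E)-4-[(3S)-3-methylpentanoyloxy]but-2-en-2-yl}bis(cyclopentadienyl)zirconium | CC[C@H](C)CC(=O)OC/C=C(\C)[Zr](Cl)(C1C=CC=C1)C1C=CC=C1 | intermediate
24 | (2E)-3-iodobut-2-en-1-yl (3S)-3-methylpentanoate | CC[C@H](C)CC(=O)OC/C=C(\C)I | intermediate
25 | 9-{2-[(1R,4aS,6S,8aS)-6-(9-borabicyclo[3.3.1]nonan-9-yloxy)-2,5,5,8a-tetramethyl-1,4,4a,5,6,7,8,8a-octahydronaphthalen-1-yl]ethyl}-9-borabicyclo[3.3.1]nonane | B1(C2CCCC1CCC2)CC[C@@H]1C(C)=CC[C@@H]2C(C)(C)[C@@H](OB3C4CCCC3CCC4)CC[C@@]12C | intermediate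
26 | (2E)-5-[(1R,4aS,6S,8aS)-6-hydroxy-2,5,5,8a-tetramethyl-1,4,4a,5,6,7,8,8a-octahydronaphthalen-1-yl]-3-methylpent-2-en-1-yl (3S)-3-methylpentanoate | CC[C@H](C)CC(=O)OC/C=C(\C)CC[C@@H]1C(C)=CC[C@@H]2C(C)(C)[C@@H](O)CC[C@@]12C | target

**Totals and risks**

Total step count: 15. Longest linear sequence: 11 steps (steps 1–3, 6–12 and 15).

Step 6. The cycloaddition may be too slow at the neopentyl-type β-carbon of the enal, bond formation may run in the reverse regiochemical sense (β-carbon to the allene carbon, if the methyl on the diene dominates), the allene may oligomerise under the Lewis acid, or facial discrimination by the catalyst may be poor. The fallback sets out from 10 and comes back at 15. The diene is changed to the 1-silyloxy diene tert-butyl(dimethyl){[(1E)-2-methylbuta-1,3-dien-1-yl]oxy}silane F1 (from commercial (E)-2-methylbut-2-enal, TBSOTf, Et3N), whose terminal oxygen dictates the orientation of the same oxazaborolidinium-catalysed Diels–Alder reaction. Endo addition should give the silyloxy cyclohexenecarbaldehyde F2, whose C9 configuration is irrelevant. KOH/MeOH aldol condensation gives the silyloxy bicyclic enone F3, [(Ph3P)CuH]6 the saturated silyloxy ketone F4, and LiBH(s-Bu)3 the axial silyloxy alcohol F5. Bu4NF then frees the allylic diol F6, MnO2 oxidises only the allylic hydroxyl to the hydroxy enone F7, and CeCl3-promoted addition of Me3SiCH2Li gives the β-hydroxysilane F8, whose Peterson elimination (KH, THF) returns 15.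

Step 11. The β,γ-unsaturated aldehyde may epimerise at C9 or suffer migration of the ring double bond into conjugation, during the oxidation or the following methylenation. The fallback sets out from 17 and comes back at 26, avoiding any carbonyl at C11. Appel iodination of the primary hydroxyl (I2, PPh3, imidazole) gives the primary iodide F9. Copper-catalysed borylation (CuI, PPh3, LiOt-Bu, bis(pinacolato)diboron) gives the pinacol boronate F10. Matteson homologation (ICH2Cl, n-BuLi, one extra equivalent for the free hydroxyl, −78 °C → rt) gives the homologated pinacol boronate F11. Suzuki–Miyaura coupling of F11 with 24 (Pd(OAc)2, SPhos, K3PO4, toluene/H2O, 80 °C) then gives 26.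

Step 5. Olefination of the α-quaternary aldehyde by the weakly nucleophilic formyl ylide may be sluggish, with competing cleavage or self-condensation of the β-keto aldehyde. The fallback sets out from 8 and comes back at 10. Horner–Wadsworth–Emmons reaction with triethyl 2-phosphonopropionate (LiCl, DBU, MeCN) gives the keto ester ethyl (2E)-2,4,4-trimethyl-5-oxohex-2-enoate F12. Reduction with i-Bu2AlH gives the diol (2E)-2,4,4-trimethylhex-2-ene-1,5-diol F13, and double Swern oxidation of both hydroxyls returns 10.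

**Further compounds**

F1 | step 6 | tert-butyl(dimethyl){[(1E)-2-methylbuta-1,3-dien-1-yl]oxy}silane | C=C/C(C)=C/O[Si](C)(C)C(C)(C)C
F2 | step 6 | (1R,2S,6S)-2-{[tert-butyl(dimethyl)silyl]oxy}-1,3-dimethyl-6-(2-methyl-3-oxobutan-2-yl)cyclohex-3-ene-1-carbaldehyde | O=C[C@@]1(C)[C@@H](O[Si](C)(C)C(C)(C)C)C(C)=CC[C@@H]1C(C)(C)C(C)=O
F3 | step 6 | (4aR,5S,8aS)-5-{[tert-butyl(dimethyl)silyl]oxy}-1,1,4a,6-tetramethyl-4a,5,8,8a-tetrahydronaphthalen-2(1H)-one | O=C1C=C[C@@]2(C)[C@@H](O[Si](C)(C)C(C)(C)C)C(C)=CC[C@@H]2C1(C)C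
F4 | step 6 | (4aR,5S,8aS)-5-{[tert-butyl(dimethyl)silyl]oxy}-1,1,4a,6-tetramethyl-3,4,4a,5,8,8a-hexahydronaphthalen-2(1H)-one | O=C1CC[C@@]2(C)[C@@H](O[Si](C)(C)C(C)(C)C)C(C)=CC[C@@H]2C1(C)C
F5 | step 6 | (2S,4aR,5S,8aR)-5-{[tert-butyl(dimethyl)silyl]oxy}-1,1,4a,6-tetramethyl-1,2,3,4,4a,5,8,8a-octahydronaphthalen-2-ol | O[C@H]1CC[C@@]2(C)[C@@H](O[Si](C)(C)C(C)(C)C)C(C)=CC[C@@H]2C1(C)C
F6 | step 6 | (1S,4aR,6S,8aR)-2,5,5,8a-tetramethyl-1,4,4a,5,6,7,8,8a-octahydronaphthalene-1,6-diol | O[C@H]1CC[C@@]2(C)[C@@H](O)C(C)=CC[C@@H]2C1(C)C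
F7 | step 6 | (4aR,6S,8aR)-6-hydroxy-2,5,5,8a-tetramethyl-4a,5,6,7,8,8a-hexahydronaphthalen-1(4H)-one | O[C@H]1CC[C@@]2(C)C(=O)C(C)=CC[C@@H]2C1(C)C
F8 | step 6 | (4aR,6S,8aR)-2,5,5,8a-tetramethyl-1-[(trimethylsilyl)methyl]-1,4,4a,5,6,7,8,8a-octahydronaphthalene-1,6-diol (C-1 epimers) | O[C@H]1CC[C@@]2(C)C(O)(C[Si](C)(C)C)C(C)=CC[C@@H]2C1(C)C
F9 | step 11 | (2S,4aR,5R,8aS)-5-(iodomethyl)-1,1,4a,6-tetramethyl-1,2,3,4,4a,5,8,8a-octahydronaphthalen-2-ol | IC[C@@H]1C(C)=CC[C@@H]2C(C)(C)[C@@H](O)CC[C@@]12C
F10 | step 11 | (2S,4aS,5R,8aS)-1,1,4a,6-tetramethyl-5-[(4,4,5,5-tetramethyl-1,3,2-dioxaborolan-2-yl)methyl]-1,2,3,4,4a,5,8,8a-octahydronaphthalen-2-ol | CC1(C)OB(C[C@@H]2C(C)=CC[C@@H]3C(C)(C)[C@@H](O)CC[C@@]23C)OC1(C)C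
F11 | step 11 | (2S,4aS,5R,8aS)-1,1,4a,6-tetramethyl-5-[2-(4,4,5,5-tetramethyl-1,3,2-dioxaborolan-2-yl)ethyl]-1,2,3,4,4a,5,8,8a-octahydronaphthalen-2-ol | CC1(C)OB(CC[C@@H]2C(C)=CC[C@@H]3C(C)(C)[C@@H](O)CC[C@@]23C)OC1(C)C
F12 | step 5 | ethyl (2E)-2,4,4-trimethyl-5-oxohex-2-enoate | CCOC(=O)/C(C)=C/C(C)(C)C(C)=O
F13 | step 5 | (2E)-2,4,4-trimethylhex-2-ene-1,5-diol | OC/C(C)=C/C(C)(C)C(C)O
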